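The cycloheptene ring consists of a five-carbon run, C5–C6(O)–C7=C8(CH3)–C9, and a two-carbon unit, C10–C1 (daucane numbering). Its C1–C5 bond is also the fusion bond to the cyclopentane. This is the pattern of a [5+2] cycloadduct. The precursor is an acyclic 3-pivaloyloxy-1,4-enyne whose alkyne terminus (C5) carries the C4 carbinol and, three atoms on, a 1,1-disubstituted alkene (C1=C10). A rhodium catalyst shifts the ester from C7 to C6 and forms C5–C1 and C9–C10 in one operation. This closes both rings and sets quaternary C1 under control of C4. Ester cleavage, hydroxyl-directed reduction and acylation finish the synthesis.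

Key step: step 7

Remark on the chemistry:
- Numbering: C1 = angular quaternary carbon (CH3); C2 and C3 = cyclopentane CH2; C4 = carbinol carbon (OH, isopropyl); C5 = ring-fusion CH; C6 = ester-bearing CH; C7=C8(CH3) = ring alkene; C9 and C10 = ring CH2.
- Assumption: 12 is carried as the mixture of C7 epimers, because C7 becomes sp2 in step 7.

Step 1
Reactants: 1 prop-2-yn-1-ol; 2 isopropylmagnesium chloride
Product: 3 3-methyl-2-methylidenebutan-1-ol
Conditions: 2 (2.5 equiv), CuI (10 mol %), THF, −10 °C to rt; then aq NH4Cl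
Reagents that add atoms: none
Why: Copper-catalysed carbomagnesiation of a propargylic alkoxide, in which the magnesium alkoxide directs the isopropyl group to the internal alkyne carbon through a chelated vinylmagnesium species and protonation gives the 2-substituted allyl alcohol; no stereocentre is formed.

Step 2
Reactants: 3 3-methyl-2-methylidenebutan-1-ol
Product: 4 [(2R)-2-(propan-2-yl)oxiran-2-yl]methanol
Conditions: Ti(OiPr)4 (10 mol %), D-(−)-diisopropyl tartrate (12 mol %), t-BuOOH, 4 Å molecular sieves, CH2Cl2, −20 °C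
Reagents that add atoms: tert-butyl hydroperoxide, CC(C)(C)OO
Why: Sharpless asymmetric epoxidation of a 2-substituted allyl alcohol, in which the D-(−)-tartrate titanium complex delivers oxygen to the alkene face that gives the (R)-epoxide and so sets C4, the only stereocentre introduced by a reagent.

Step 3
Reactants: 4 [(2R)-2-(propan-2-yl)oxiran-2-yl]methanol; 5 (2-methylallyl)magnesium chloride
Product: 6 (2R)-5-methyl-2-(propan-2-yl)hex-5-ene-1,2-diol
Conditions: 5 (3 equiv), CuI (10 mol %), THF, −40 to 0 °C; then aq NH4Cl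
Reagents that add atoms: none
Why: Copper-catalysed SN2 opening of a 2,2-disubstituted epoxide at its unsubstituted CH2 carbon (the first equivalent of 5 only deprotonates the alcohol), so the C4–O bond and the configuration at C4 stay untouched.

Step 4
Reactants: 6 (2R)-5-methyl-2-(propan-2-yl)hex-5-ene-1,2-diol
Product: 7 (2R)-2-hydroxy-5-methyl-2-(propan-2-yl)hex-5-enal
Conditions: IBX (1.3 equiv), DMSO–THF, rt
Reagents that add atoms: none
Why: IBX oxidation takes the primary alcohol to the aldehyde, cannot touch the tertiary alcohol, does not cleave 1,2-diols and leaves the alkene alone; C4 has no α-hydrogen and cannot epimerise.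

Step 5
Reactants: 7 (2R)-2-hydroxy-5-methyl-2-(propan-2-yl)hex-5-enal
Product: 8 (3R)-6-methyl-3-(propan-2-yl)hept-6-en-1-yn-3-ol
Conditions: dimethyl (1-diazo-2-oxopropyl)phosphonate (1.3 equiv), K2CO3 (2 equiv), MeOH, 0 °C to rt
Reagents that add atoms: dimethyl (1-diazo-2-oxopropyl)phosphonate, CC(=O)C(=[N+]=[N-])P(=O)(OC)OC
Why: Ohira–Bestmann variant of the Seyferth–Gilbert homologation converts the aldehyde carbon (C5) and the diazo carbon (C6) into the terminal alkyne under mild base that leaves the quaternary C4 carbinol unchanged.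

Step 6
Reactants: 8 (3R)-6-methyl-3-(propan-2-yl)hept-6-en-1-yn-3-ol; 9 methacrolein
Product: 12 (6R)-6-hydroxy-2,9-dimethyl-6-(propan-2-yl)deca-1,9-dien-4-yn-3-yl 2,2-dimethylpropanoate (C7 epimers), via dilithiated enynol 10 (not isolated), via dilithium dialkoxide 11 (not isolated)
Conditions: n-BuLi (2.1 equiv), THF, −78 °C; 9 (1.1 equiv); then t-BuCOCl (1.05 equiv), −78 to 0 °C; H2O
Reagents that add atoms: pivaloyl chloride, CC(C)(C)C(=O)Cl
Why: Acetylide 1,2-addition to an enal followed by acylation in the same flask, in which the bulky acid chloride should take only the unhindered secondary alkoxide and leave the tertiary alkoxide flanked by isopropyl and alkynyl groups; the new C7 centre is not controlled and need not be.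

Step 7
Reactants: 12 (6R)-6-hydroxy-2,9-dimethyl-6-(propan-2-yl)deca-1,9-dien-4-yn-3-yl 2,2-dimethylpropanoate
Product: 14 (3R,8aS)-3-hydroxy-6,8a-dimethyl-3-(propan-2-yl)-1,2,3,7,8,8a-hexahydroazulen-4-yl 2,2-dimethylpropanoate, via rhodacyclohexadiene 13 (not isolated)
Conditions: [Rh(cod)2]BF4 (10 mol %), P[OCH(CF3)2]3 (20 mol %), ClCH2CH2Cl, 70 °C
Reagents that add atoms: none
Why: Proposed new method: the cationic monovalent rhodium catalyst binds the C5≡C6 alkyne, the pivalate carbonyl oxygen adds to C6 while the C7–O bond breaks (1,2-acyloxy migration), and the resulting rhodium dienylcarbene at C5 closes onto C9 to rhodacyclohexadiene 13, so that C5 to C9 act as one five-carbon unit. The tethered C1=C10 alkene then inserts into the Rh–C5 bond (5-exo-trig closure of the cyclopentane, bond C5–C1), and C(sp3)–C(sp3) reductive elimination from the eight-membered rhodacycle joins C10 to C9 (closure of the cycloheptadiene) and frees the catalyst. The closest known reaction type is the rhodium-catalysed [5+2] cycloaddition of 3-acyloxy-1,4-enynes, established for tethered alkenes when the tether starts at the enyne alkene and for tethered alkynes when it starts at the alkyne terminus, so only the pairing of an alkyne-terminus tether with an alkene is untested. C1 is the only new stereocentre and is controlled by C4: in the coplanar insertion transition state the angular methyl lies syn, across sp2 C5, to one C4 substituent, and this should be the small OH rather than the isopropyl group, which gives the cis OH/CH3 relation of the target. The step needs 1,2- over 1,3-acyloxy migration, which the fully substituted C4 (shielding C5 from the ester oxygen) and chelation of rhodium by the 1,6-enyne should secure, and it needs insertion to outrun collapse of 13 to a cyclopentadiene, which the three-atom tether and the electron-poor phosphite should favour. C7 becomes sp2, so both epimers of 12 converge on 14.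

Step 8
Reactants: 14 (3R,8aS)-3-hydroxy-6,8a-dimethyl-3-(propan-2-yl)-1,2,3,7,8,8a-hexahydroazulen-4-yl 2,2-dimethylpropanoate
Product: 16 (3R,3aR,8aS)-3-hydroxy-6,8a-dimethyl-3-(propan-2-yl)-2,3,3a,7,8,8a-hexahydroazulen-4(1H)-one, via potassium dienolate 15 (not isolated)
Conditions: K2CO3 (0.2 equiv), MeOH, 0 °C to rt
Reagents that add atoms: none
Why: Base-catalysed transesterification of an activated enol ester releases the cross-conjugated enolate, and reversible protonation sets C5 under thermodynamic control in favour of the trans-fused epimer, in which C6 is cis to the C4 hydroxyl (hydrogen bond to the C6 carbonyl) and trans to the isopropyl group.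

Step 9
Reactants: 16 (3R,3aR,8aS)-3-hydroxy-6,8a-dimethyl-3-(propan-2-yl)-2,3,3a,7,8,8a-hexahydroazulen-4(1H)-one
Product: 17 (3R,3aS,4S,8aS)-6,8a-dimethyl-3-(propan-2-yl)-1,2,3,3a,4,7,8,8a-octahydroazulene-3,4-diol
Conditions: Me4NBH(OAc)3 (5 equiv), MeCN–AcOH, −30 to −10 °C
Reagents that add atoms: none
Why: Evans–Saksena reduction, in which the C4 hydroxyl exchanges onto boron and hydride is delivered inside the molecule to the C6 carbonyl from the hydroxyl-bearing face, so that the 1,3-anti diol (C6 configuration of the target) should form by 1,2-reduction only.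

Step 10
Reactants: 17 (3R,3aS,4S,8aS)-6,8a-dimethyl-3-(propan-2-yl)-1,2,3,3a,4,7,8,8a-octahydroazulene-3,4-diol; 18 4-acetoxybenzoic acid
Product: 19 (3R,3aS,4S,8aS)-3-hydroxy-6,8a-dimethyl-3-(propan-2-yl)-1,2,3,3a,4,7,8,8a-octahydroazulen-4-yl 4-(acetyloxy)benzoate
Conditions: 18 (1.5 equiv), DCC (1.6 equiv), DMAP (20 mol %), CH2Cl2, rt
Reagents that add atoms: none
Why: Steglich esterification acylates the secondary allylic C6 hydroxyl with retention, while the tertiary C4 hydroxyl is too hindered to react and the neutral conditions avoid allylic ionisation.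

Step 11
Reactants: 19 (3R,3aS,4S,8aS)-3-hydroxy-6,8a-dimethyl-3-(propan-2-yl)-1,2,3,3a,4,7,8,8a-octahydroazulen-4-yl 4-(acetyloxy)benzoate
Product: 20 (3R,3aS,4S,8aS)-3-hydroxy-6,8a-dimethyl-3-(propan-2-yl)-1,2,3,3a,4,7,8,8a-octahydroazulen-4-yl 4-hydroxybenzoate
Conditions: pyrrolidine (3 equiv), CH2Cl2, 0 °C to rt
Reagents that add atoms: none
Why: Chemoselective aminolysis, in which the aryl acetate (phenoxide leaving group) is far more reactive than the hindered secondary alkyl benzoate, so only the phenol should be set free and no stereocentre is touched.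

Compound list
1 | prop-2-yn-1-ol | C#CCO | starting material
2 | isopropylmagnesium chloride | CC(C)[Mg]Cl | starting material
3 | 3-methyl-2-methylidenebutan-1-ol | C=C(CO)C(C)C | intermediate
4 | [(2R)-2-(propan-2-yl)oxiran-2-yl]methanol | OC[C@]1(C(C)C)CO1 | intermediate
5 | (2-methylallyl)magnesium chloride | C=C(C)C[Mg]Cl | starting material
6 | (2R)-5-methyl-2-(propan-2-yl)hex-5-ene-1,2-diol | OC[C@](O)(C(C)C)CCC(C)=C | intermediate
7 | (2R)-2-hydroxy-5-methyl-2-(propan-2-yl)hex-5-enal | O=C[C@](O)(C(C)C)CCC(C)=C | intermediate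
8 | (3R)-6-methyl-3-(propan-2-yl)hept-6-en-1-yn-3-ol | C#C[C@](O)(C(C)C)CCC(C)=C | intermediate
9 | methacrolein | C=C(C)C=O | starting material
10 | dilithiated enynol (lithium acetylide and lithium alkoxide of 8) | [Li]C#C[C@](O[Li])(C(C)C)CCC(C)=C | intermediate
11 | dilithium dialkoxide of the methacrolein adduct (C7 epimers) | [Li]OC(C#C[C@](O[Li])(C(C)C)CCC(C)=C)C(C)=C | intermediate
12 | (6R)-6-hydroxy-2,9-dimethyl-6-(propan-2-yl)deca-1,9-dien-4-yn-3-yl 2,2-dimethylpropanoate (C7 epimers) | C=C(C)C(OC(=O)C(C)(C)C)C#C[C@](O)(C(C)C)CCC(C)=C | intermediate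
13 | rhodacyclohexadiene (Rh bound to C5 and C9, further ligands omitted) | CC1=CC(OC(=O)C(C)(C)C)=C([Rh]C1)[C@](O)(C(C)C)CCC(C)=C | intermediate
14 | (3R,8aS)-3-hydroxy-6,8a-dimethyl-3-(propan-2-yl)-1,2,3,7,8,8a-hexahydroazulen-4-yl 2,2-dimethylpropanoate | CC1=CC(OC(=O)C(C)(C)C)=C2[C@@](C)(CC1)CC[C@@]2(O)C(C)C | intermediate
15 | potassium dienolate of 16 | [K+].CC1=CC([O-])=C2[C@@](C)(CC1)CC[C@@]2(O)C(C)C | intermediate
16 | (3R,3aR,8aS)-3-hydroxy-6,8a-dimethyl-3-(propan-2-yl)-2,3,3a,7,8,8a-hexahydroazulen-4(1H)-one | CC1=CC(=O)[C@@H]2[C@@](C)(CC1)CC[C@@]2(O)C(C)C | intermediate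
17 | (3R,3aS,4S,8aS)-6,8a-dimethyl-3-(propan-2-yl)-1,2,3,3a,4,7,8,8a-octahydroazulene-3,4-diol | CC1=C[C@H](O)[C@@H]2[C@@](C)(CC1)CC[C@@]2(O)C(C)C | intermediate
18 | 4-acetoxybenzoic acid | CC(=O)Oc1ccc(cc1)C(=O)O | starting material
19 | (3R,3aS,4S,8aS)-3-hydroxy-6,8a-dimethyl-3-(propan-2-yl)-1,2,3,3a,4,7,8,8a-octahydroazulen-4-yl 4-(acetyloxy)benzoate | CC1=C[C@H](OC(=O)c2ccc(OC(C)=O)cc2)[C@@H]2[C@@](C)(CC1)CC[C@@]2(O)C(C)C | intermediate
20 | (3R,3aS,4S,8aS)-3-hydroxy-6,8a-dimethyl-3-(propan-2-yl)-1,2,3,3a,4,7,8,8a-octahydroazulen-4-yl 4-hydroxybenzoate | CC1=C[C@H](OC(=O)c2ccc(O)cc2)[C@@H]2[C@@](C)(CC1)CC[C@@]2(O)C(C)C | target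

Total step count: 11. Longest linear sequence: 11 steps (1 to 20).

Steps most likely to fail

**Step 7 (key step).** The ester may migrate 1,3 and give an allenyl ester. Rhodacycle 13 may collapse to a cyclopentadiene before the hindered alkene inserts. The alkene may also insert with poor facial selectivity at C1. The fallback uses known chemistry, still forms C5–C1 and C9–C10 in one operation, sets out from 7 and comes back at 16.
- Aldehyde 7 is treated with 4-methylfuran-2-yllithium (3-methylfuran, lithium 2,2,6,6-tetramethylpiperidide, THF, −78 °C) to give the furyl diol F1.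
- Achmatowicz rearrangement (NBS, NaHCO3, THF–H2O, 0 °C) gives the hydroxypyranone F2, and Ac2O–pyridine gives the acetoxypyranone F3.
- DBU in MeCN at 60 to 80 °C eliminates acetic acid to the 3-oxidopyrylium ylide. Its intramolecular [5+2] cycloaddition to the tethered alkene gives the oxa-bridged enone F4. The C4 hydroxyl, hydrogen-bonded to the oxido oxygen, and the isopropyl group, turned to the ring-oxygen side, should give the same C1/C4 relation.
- SmI2 (THF–MeOH) cleaves the C5–O bond next to the ketone and gives the γ-hydroxy enone F5.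
- Ac2O–DMAP gives the γ-acetoxy enone F6.
- A second, vinylogous SmI2 reduction followed by DBU for re-conjugation gives 16.

**Step 8.** The C4 alkoxide of the β-hydroxy ketone may trigger retro-aldol opening of the cyclopentane under the basic methanolysis, or equilibration at C5 may stay incomplete. The fallback sets out from 14 and comes back at 16. The C4 hydroxyl is masked first (Et3SiOTf, 2,6-lutidine, CH2Cl2) to give the silyl ether F7. Methanolysis and equilibration (K2CO3, MeOH) then run without a free alkoxide and give the silylated enone F8. HF·pyridine in THF removes the silyl group under non-basic conditions to give 16.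

**Step 9.** Ligand exchange at the hindered tertiary hydroxyl may be slow, so that undirected hydride attack lowers the facial selectivity at C6. The fallback sets out from 16 and comes back at 19. The opposite alcohol is made on purpose by chelation-controlled reduction (Zn(BH4)2, Et2O, −20 °C), which should give the 1,3-syn diol F9. A Mitsunobu esterification with 18 (PPh3, DIAD, toluene, 0 °C) inverts C6 and gives 19 directly.

Further compounds
F1 | step 7 | (2R)-5-methyl-1-(4-methylfuran-2-yl)-2-(propan-2-yl)hex-5-ene-1,2-diol (C5 epimers) | Cc1coc(C(O)[C@](O)(C(C)C)CCC(C)=C)c1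
F2 | step 7 | 6-hydroxy-2-[(3R)-3-hydroxy-2,6-dimethylhept-6-en-3-yl]-5-methyl-2H-pyran-3(6H)-one | CC1=CC(=O)C(OC1O)[C@](O)(C(C)C)CCC(C)=C
F3 | step 7 | 6-[(3R)-3-hydroxy-2,6-dimethylhept-6-en-3-yl]-3-methyl-5-oxo-5,6-dihydro-2H-pyran-2-yl acetate | CC1=CC(=O)C(OC1OC(C)=O)[C@](O)(C(C)C)CCC(C)=C
F4 | step 7 | oxa-bridged enone (16 with an oxygen bridge between C5 and C9) | CC1=CC(=O)[C@]23O[C@H]1C[C@@]2(C)CC[C@@]3(O)C(C)C
F5 | step 7 | γ-hydroxy enone (9-hydroxy derivative of 16) | CC1=CC(=O)[C@@H]2[C@@](C)(C[C@@H]1O)CC[C@@]2(O)C(C)C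
F6 | step 7 | γ-acetoxy enone (9-acetoxy derivative of 16) | CC1=CC(=O)[C@@H]2[C@@](C)(C[C@@H]1OC(C)=O)CC[C@@]2(O)C(C)C
F7 | step 8 | C4 triethylsilyl ether of 14 | CC1=CC(OC(=O)C(C)(C)C)=C2[C@@](C)(CC1)CC[C@@]2(O[Si](CC)(CC)CC)C(C)C
F8 | step 8 | C4 triethylsilyl ether of 16 | CC1=CC(=O)[C@@H]2[C@@](C)(CC1)CC[C@@]2(O[Si](CC)(CC)CC)C(C)C
F9 | step 9 | C6 epimer of 17 (1,3-syn diol) | CC1=C[C@@H](O)[C@@H]2[C@@](C)(CC1)CC[C@@]2(O)C(C)C
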